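**Reading time.** Move the reading in birch from 6.00 h to 40.0 h and the share of target in the two products goes from 70.2% to 70.5%.

in all of them: enzyme 0.05 mol%
- birch: starting material 0.11 M; second substrate 1 equiv; run made earlier
- maple: starting material 0.11 M; second substrate 0.50 equiv; run made earlier
- ash: starting material 0.11 M; second substrate 2 equiv; run made earlier
- oak: starting material 0.17 M; second substrate 1 equiv; run made earlier
- Friday's: starting material 0.11 M; second substrate 1.00 equiv; a single well-mixed tank run continuously and read at steady state, 40 h in it on average
- Tuesday's: starting material 0.11 M (fed, over 32.0 h); second substrate 1.00 equiv; a stirred flask in which starting material is dosed at a steady rate over 32.0 h without added volume, worked up at 40 h; time 40 h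
- Wednesday's: starting material 0.11 M; second substrate 1.00 equiv (fed, over 32.0 h); a stirred flask in which second substrate is dosed at a steady rate over 32.0 h without added volume, worked up at 40 h; time 40 h
- Saturday's: starting material 0.11 M; second substrate 1.00 equiv; everything together in a closed stirred flask, run for 40 h; time 40 h

| run | time / h | target / % | uncatalysed product / % |
|---|---|---|---|
| birch | 6.00 | 12.7 | 5.4 |
| birch | 12.0 | 22.3 | 9.9 |
| birch | 15.0 | 27.9 | 12.5 |
| birch | 25.0 | 41.3 | 17.5 |
| birch | 30.0 | 46.4 | 18.8 |
| birch | 40.0 | 54.3 | 22.7 |
| maple | 4.00 | 8.5 | 4.3 |
| maple | 6.00 | 12.8 | 6.0 |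
| maple | 8.00 | 17.3 | 6.7 |
| maple | 15.0 | 29.5 | 11.6 |
| maple | 20.0 | 36.4 | 14.3 |
| maple | 30.0 | 47.6 | 18.5 |
| maple | 50.0 | 60.7 | 23.5 |
| ash | 2.50 | 4.0 | 2.0 |
| ash | 8.00 | 12.5 | 7.0 |
| ash | 15.0 | 23.8 | 12.1 |
| ash | 20.0 | 30.7 | 16.5 |
| ash | 30.0 | 42.8 | 18.9 |
| ash | 40.0 | 50.9 | 22.3 |
| ash | 50.0 | 56.5 | 24.8 |
| oak | 4.00 | 9.1 | 4.1 |
| oak | 12.0 | 27.7 | 10.1 |
| oak | 20.0 | 40.7 | 14.2 |
| oak | 30.0 | 52.6 | 18.4 |
| oak | 50.0 | 65.8 | 21.9 |

(standard deviation of a reading: 0.5 percentage points)

- the stated concentrations are those of everything mixed, before any reaction; amounts are the same in each set-up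
- the feed brings no volume worth counting
- the earlier runs were made in a closed, stirred flask

* the set-up with the highest share of target in all that became target or uncatalysed product, at the outlet or at the end ("none" if the first two lie within 2 percentage points) (Friday's / Tuesday's / Wednesday's / Saturday's / none)
* share of target in all that became target or uncatalysed product, at the outlet or at the end, Friday's
* share of target in all that became target or uncatalysed product, at the outlet or at the end, Tuesday's
* share of target in all that became target or uncatalysed product, at the outlet or at the end, Wednesday's
* share of target in all that became target or uncatalysed product, at the outlet or at the end, Saturday's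

**Two rates.** Birch starts with target forming at 0.0212 /h of the charge and uncatalysed product at 0.00900 /h. Between its last two readings these rates have slowed by factors of 2.68 and 2.31, close within the scatter. That common slowing cancels in a quotient, so I carry the split ratio, target formed per uncatalysed product formed, the usual selectivity factor: birch reads 2.39.

**What moves it.** Maple, with less second substrate, reads 2.58, and ash, with more, reads 2.28. Oak, with every concentration raised by one factor at the same loading, reads 3.00, so the ratio goes roughly as that factor to the power 0.524, a reading from two last points at different times. I lay this power on c(enzyme), which rose with the rest, as an assumption.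

**My reckoning.** Saturday's repeats birch's recipe, so I place it at birch's 70.5%. The other set-ups, with the same charges, I guess near maple's 72.1%, since maple's ratio stands above birch's and ash's. That gap of 1.6 percentage points is smaller than the margin, so I expect no winner.

**The forecast.** It gave 71% for Friday's, 73% for Tuesday's, 72% for Wednesday's and 70.5% for Saturday's, hence none. Of oak it says: “Oak's better ratio fits this, since its enzyme concentration is higher”. Its Tuesday's figure stands above my 72.1%.

**The result.** Friday's gives 72.0%, Tuesday's 72.2%, Wednesday's 71.9% and Saturday's 71.0%, so the answer is none.

    starting material + enzyme ⇌ complex A (K = 12.0 /M, k = 5.10 /M/s)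
    2 enzyme ⇌ resting dimer, settled at all times (K = 2.10 × 10⁶ /M)
    second substrate + enzyme ⇌ complex B (K = 110 /M, k = 24.0 /M/s)
    complex A → enzyme + target (k = 0.320 /s)
    starting material → uncatalysed product (k = 2.80 × 10⁻⁶ /s)
    complex B → enzyme + second product (k = 0.110 /s)

**Ratio reused.** The spread is 1.2 points, and Saturday's split ratio comes to 2.45 beside birch's reading of 2.39. Now take Saturday's with enzyme lowered from 0.05 mol% to 0.02 mol%. The power read from oak, laid on enzyme by itself, brings the ratio down to 1.48, a share of 59.7%. The neighbour flask gives 57.4%, with 38.2% of its starting material unused at the end.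

The numbers in the tables were generated by integration for substances that don't exist, noise included.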